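Ring B (C5–C10, terpenoid numbering) is a cyclohexene whose C8=C9 double bond is the signature of a [4+2] union of a C7=C8–C9=C10 diene with a C5=C6 dienophile, and C1–C4 of ring A are the four-carbon tether between C10 and C5. An imidazolidinone-catalysed intramolecular Diels–Alder reaction of an acyclic trienal therefore forms C5–C10 and C6–C7, closes rings A and B and sets C5 and C10 in a single operation; the activating C6 formyl group is then excised. The precursor carries a stereodefined tetrasubstituted diene, a gem-dimethyl E-enal and the C11–C12 arm as a silyl ether. The side chain follows by B-alkyl Suzuki coupling at C12 and butenolide annulation.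

Key step: step 9

Atom labels: C1–C10 are the decalin carbons (ring A = C1–C5 and C10, ring B = C5–C10), C11–C12 the two-carbon arm on C9, C13 the side-chain alkene carbon bearing CH2OH, C14 and C15 the two CH carbons leading to the furanone.

Assumption: the facial sense of the (2S,5S)-imidazolidinone is taken from the accepted shielding model of its E-iminium ions, which predicts the 5S,10S series; should the sense prove opposite, the (2R,5R) catalyst would be used.

Step 1
Reactants: 1 but-3-yn-1-ol; 2 1-bromo-3-chloropropane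
Product: 4 7-chlorohept-3-yn-1-ol, via dilithium salt of but-3-yn-1-ol 3 (not isolated)
Conditions: n-BuLi (2.1 equiv), THF, −78 → −20 °C; then 2, DMPU, −78 °C → rt; H2O
Reagents that add atoms: none
Why: Double deprotonation gives an alkoxide–acetylide whose carbon terminus is the more reactive nucleophile and displaces bromide in preference to chloride (SN2 alkylation of an acetylide).

Step 2
Reactants: 4 7-chlorohept-3-yn-1-ol
Product: 6 (3E)-7-chloro-3-iodo-4-methylhept-3-en-1-ol, via cyclic alkenylmagnesium alkoxide 5 (not isolated)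
Conditions: MeMgBr (5 equiv), Fe(acac)3 (15 mol%), THF, −78 → 0 °C; then I2, THF, −78 → 0 °C; aq. Na2S2O3
Reagents that add atoms: methylmagnesium bromide, C[Mg]Br; iodine, II
Why: Alkoxide-directed iron-catalysed syn-carbomagnesiation of the homopropargylic alcohol should deliver methyl to the distal alkyne carbon (C10) and magnesium to the proximal one (C9) in a five-membered chelate, so that iodinolysis with retention fixes the tetrasubstituted geometry (methyl cis to iodine), the primary chloride being inert to the Grignard reagent at this temperature.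

Step 3
Reactants: 6 (3E)-7-chloro-3-iodo-4-methylhept-3-en-1-ol; 7 4,4,5,5-tetramethyl-2-(prop-1-en-2-yl)-1,3,2-dioxaborolane
Product: 8 (3E)-7-chloro-4-methyl-3-(prop-1-en-2-yl)hept-3-en-1-ol
Conditions: PdCl2(dppf) (5 mol%), K3PO4, 1,4-dioxane/H2O (4:1), 70 °C
Reagents that add atoms: none
Why: Suzuki–Miyaura coupling of an alkenyl iodide proceeds with retention of alkene geometry and tolerates the free hydroxyl group and the alkyl chloride, which completes the diene with the tether trans to the isopropenyl group.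

Step 4
Reactants: 8 (3E)-7-chloro-4-methyl-3-(prop-1-en-2-yl)hept-3-en-1-ol
Product: 9 [(3E)-7-chloro-4-methyl-3-(prop-1-en-2-yl)hept-3-en-1-yl]oxy-triisopropylsilane
Conditions: i-Pr3SiCl, imidazole, DMF, rt
Reagents that add atoms: chlorotriisopropylsilane, CC(C)[Si](Cl)(C(C)C)C(C)C
Why: Standard silylation of a primary alcohol gives a bulky silyl ether that should withstand the amide base, the hydride reductions and the acidic cycloaddition medium that follow.

Step 5
Reactants: 9 [(3E)-7-chloro-4-methyl-3-(prop-1-en-2-yl)hept-3-en-1-yl]oxy-triisopropylsilane; 10 2-methylpropanenitrile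
Product: 12 (6E)-2,2,6,8-tetramethyl-7-[2-(triisopropylsilyloxy)ethyl]nona-6,8-dienenitrile, via lithiated 2-methylpropanenitrile 11 (not isolated)
Conditions: LiN(i-Pr)2, 10, THF, −78 °C; then 9, DMPU, Bu4NI (10 mol%), −78 → 40 °C
Reagents that add atoms: none
Why: SN2 alkylation of the α-lithiated nitrile at the primary chloride (iodide catalysis) installs the quaternary C4, and neither the diene nor the silyl ether is acidic or electrophilic enough to interfere.

Step 6
Reactants: 12 (6E)-2,2,6,8-tetramethyl-7-[2-(triisopropylsilyloxy)ethyl]nona-6,8-dienenitrile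
Product: 14 (6E)-2,2,6,8-tetramethyl-7-[2-(triisopropylsilyloxy)ethyl]nona-6,8-dienal, via N-diisobutylaluminio aldimine 13 (not isolated)
Conditions: i-Bu2AlH (1.3 equiv), toluene, −78 → 0 °C; then aq. AcOH/NaOAc (pH 5), 0 °C
Reagents that add atoms: water, O
Why: Hydride addition to the tertiary nitrile stops at the N-aluminio aldimine, which buffered hydrolysis converts into the aldehyde without exposing the diene to strong acid (nitrile-to-aldehyde reduction).

Step 7
Reactants: 14 (6E)-2,2,6,8-tetramethyl-7-[2-(triisopropylsilyloxy)ethyl]nona-6,8-dienal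
Product: 15 (2E,8E)-N-methoxy-N,4,4,8,10-pentamethyl-9-[2-(triisopropylsilyloxy)ethyl]undeca-2,8,10-trienamide
Conditions: (EtO)2P(O)CH2C(O)N(OMe)Me, NaH, THF, 0 °C → rt
Reagents that add atoms: diethyl {2-[methoxy(methyl)amino]-2-oxoethyl}phosphonate, CCOP(=O)(OCC)CC(=O)N(C)OC
Why: Horner–Wadsworth–Emmons olefination of the non-enolisable neopentyl aldehyde with a stabilised phosphonate anion should give the E-enamide, the bulky quaternary neighbour reinforcing the usual E preference.

Step 8
Reactants: 15 (2E,8E)-N-methoxy-N,4,4,8,10-pentamethyl-9-[2-(triisopropylsilyloxy)ethyl]undeca-2,8,10-trienamide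
Product: 17 (2E,8E)-4,4,8,10-tetramethyl-9-[2-(triisopropylsilyloxy)ethyl]undeca-2,8,10-trienal, via aluminium-chelated hemiaminal 16 (not isolated)
Conditions: i-Bu2AlH (1.2 equiv), THF, −78 °C; aq. potassium sodium tartrate
Reagents that add atoms: none
Why: 1,2-Hydride addition to the Weinreb amide gives a stable five-membered aluminium chelate that collapses to the E-enal only on work-up, so over-reduction is avoided (Weinreb amide reduction).

Step 9
Reactants: 17 (2E,8E)-4,4,8,10-tetramethyl-9-[2-(triisopropylsilyloxy)ethyl]undeca-2,8,10-trienal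
Product: 20 (1S,4aS,8aS)-3,4a,8,8-tetramethyl-4-[2-(triisopropylsilyloxy)ethyl]-1,2,4a,5,6,7,8,8a-octahydronaphthalene-1-carbaldehyde, via trienal iminium trifluoroacetate 18 (not isolated), via cycloadduct iminium trifluoroacetate 19 (not isolated)
Conditions: (2S,5S)-5-benzyl-2-tert-butyl-3-methylimidazolidin-4-one·CF3CO2H (20 mol%), MeCN/H2O (98:2), 0 °C → rt
Reagents that add atoms: water, O
Why: Proposed new method: the enal condenses with the secondary amine salt to E-iminium ion 18, whose lowered LUMO lets the tethered diene add suprafacially in one concerted but asynchronous [4+2] event that forms C6–C7 and C5–C10, and hydrolysis of cycloadduct iminium 19 returns the catalyst; the closest known reaction type is the imidazolidinone-catalysed intramolecular Diels–Alder reaction of deca-2,7,9-trienals, which has not been shown for a fully substituted diene terminus that must become an all-carbon quaternary centre. Ring B closes through both new bonds of the cycloaddition, and ring A closes at the same time as the six-membered ring spanned by the C1–C4 tether and the new C5–C10 bond (fused, type 1 mode). C5 is controlled by the catalyst, whose benzyl group covers one face of the iminium π-system so that C10 bonds to the open face (predicted 5S with the 2S,5S catalyst); C10 is controlled relative to C5 by the E geometry of C9=C10 together with the endo transition state (formyl under the diene, tether anti), which places H-5 and the C10 methyl group trans; C6 follows from the E-enal geometry and is erased in step 10. The step needs endo over exo selectivity (trans versus cis ring fusion) and π-facial selectivity, the former secured by the E-enal and the chair-like four-carbon tether, the latter by the catalyst, while regiochemistry is enforced by the tether. Reactivity is the real uncertainty, because the 1,1,2,3-tetrasubstituted diene reaches its cisoid form only with strain and is acid-sensitive, hence the mild trifluoroacetate salt and slow warming.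

Step 10
Reactants: 20 (1S,4aS,8aS)-3,4a,8,8-tetramethyl-4-[2-(triisopropylsilyloxy)ethyl]-1,2,4a,5,6,7,8,8a-octahydronaphthalene-1-carbaldehyde
Product: 21 triisopropyl{2-[(4aS,8aS)-2,5,5,8a-tetramethyl-3,4,4a,5,6,7,8,8a-octahydronaphthalen-1-yl]ethoxy}silane
Conditions: RhCl(PPh3)3 (1.1 equiv), PhCN, 130 °C
Reagents that add atoms: none
Why: Tsuji–Wilkinson decarbonylation (formyl C–H oxidative addition, CO extrusion, C–H reductive elimination) should replace the formyl group by hydrogen, removing the C6 stereocentre while C5, C10 and the tetrasubstituted alkene stay untouched.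

Step 11
Reactants: 21 triisopropyl{2-[(4aS,8aS)-2,5,5,8a-tetramethyl-3,4,4a,5,6,7,8,8a-octahydronaphthalen-1-yl]ethoxy}silane
Product: 22 2-[(4aS,8aS)-2,5,5,8a-tetramethyl-3,4,4a,5,6,7,8,8a-octahydronaphthalen-1-yl]ethan-1-ol
Conditions: Bu4NF, THF, rt
Reagents that add atoms: none
Why: Fluoride-induced cleavage of the silyl ether is driven by the strong Si–F bond and touches nothing else in this hydrocarbon-like molecule.

Step 12
Reactants: 22 2-[(4aS,8aS)-2,5,5,8a-tetramethyl-3,4,4a,5,6,7,8,8a-octahydronaphthalen-1-yl]ethan-1-ol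
Product: 23 (4aS,8aS)-1-(2-iodoethyl)-2,5,5,8a-tetramethyl-3,4,4a,5,6,7,8,8a-octahydronaphthalene
Conditions: I2, PPh3, imidazole, CH2Cl2, 0 °C → rt
Reagents that add atoms: iodine, II
Why: Appel-type iodination converts the primary alcohol into the iodide by SN2 displacement of the alkoxyphosphonium ion under neutral conditions that leave the alkene in place.

Step 13
Reactants: 24 but-2-yne-1,4-diol
Product: 25 4-{[tert-butyl(dimethyl)silyl]oxy}but-2-yn-1-ol
Conditions: NaH (1.0 equiv), THF, 0 °C → rt; then t-BuMe2SiCl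
Reagents that add atoms: tert-butyl(chloro)dimethylsilane, CC(C)(C)[Si](C)(C)Cl
Why: Silylation through the sparingly soluble monosodium alkoxide of the symmetrical diol should give the mono-ether selectively.

Step 14
Reactants: 25 4-{[tert-butyl(dimethyl)silyl]oxy}but-2-yn-1-ol
Product: 27 (2Z)-4-{[tert-butyl(dimethyl)silyl]oxy}-3-iodobut-2-en-1-ol, via cyclic alkenylalanate 26 (not isolated)
Conditions: NaAlH2(OCH2CH2OMe)2 (1.5 equiv), THF, 0 °C → rt; EtOAc; then I2, −78 → 0 °C
Reagents that add atoms: iodine, II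
Why: Hydroxyl-directed trans-hydroalumination through a five-membered cyclic alanate places aluminium on C3 cis to the carbinol carbon, and iodinolysis with retention gives the Z-iodoalkene.

Step 15
Reactants: 23 (4aS,8aS)-1-(2-iodoethyl)-2,5,5,8a-tetramethyl-3,4,4a,5,6,7,8,8a-octahydronaphthalene; 27 (2Z)-4-{[tert-butyl(dimethyl)silyl]oxy}-3-iodobut-2-en-1-ol
Product: 30 (2E)-3-{[tert-butyl(dimethyl)silyloxy]methyl}-5-[(4aS,8aS)-2,5,5,8a-tetramethyl-3,4,4a,5,6,7,8,8a-octahydronaphthalen-1-yl]pent-2-en-1-ol, via alkyllithium 28 (not isolated), via lithium alkylborate 29 (not isolated)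
Conditions: t-BuLi (2.1 equiv), Et2O, −78 °C; 9-methoxy-9-borabicyclo[3.3.1]nonane, THF, −78 °C → rt; then 27, PdCl2(dppf) (5 mol%), AsPh3, aq. K3PO4, DMF, rt
Reagents that add atoms: none
Why: B-alkyl Suzuki–Miyaura coupling, in which lithium–iodine exchange and capture by the borinate give an alkylborate that transfers its primary alkyl group to palladium and couples with the alkenyl iodide with retention, forms C12–C13 and fixes the C13=C14 geometry (C12 cis to C15) in the presence of the free hydroxyl group.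

Step 16
Reactants: 30 (2E)-3-{[tert-butyl(dimethyl)silyloxy]methyl}-5-[(4aS,8aS)-2,5,5,8a-tetramethyl-3,4,4a,5,6,7,8,8a-octahydronaphthalen-1-yl]pent-2-en-1-ol
Product: 31 (2E)-3-{[tert-butyl(dimethyl)silyloxy]methyl}-5-[(4aS,8aS)-2,5,5,8a-tetramethyl-3,4,4a,5,6,7,8,8a-octahydronaphthalen-1-yl]pent-2-enal
Conditions: MnO2, CH2Cl2, rt
Reagents that add atoms: none
Why: MnO2 oxidises the allylic alcohol selectively under neutral heterogeneous conditions that should neither isomerise the enal nor affect the isolated tetrasubstituted alkene or the silyl ether.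

Step 17
Reactants: 31 (2E)-3-{[tert-butyl(dimethyl)silyloxy]methyl}-5-[(4aS,8aS)-2,5,5,8a-tetramethyl-3,4,4a,5,6,7,8,8a-octahydronaphthalen-1-yl]pent-2-enal; 32 4-methylfuran-2(5H)-one
Product: 35 (5Z)-5-[(2E)-3-{[tert-butyl(dimethyl)silyloxy]methyl}-5-[(4aS,8aS)-2,5,5,8a-tetramethyl-3,4,4a,5,6,7,8,8a-octahydronaphthalen-1-yl]pent-2-en-1-ylidene]-4-methylfuran-2(5H)-one, via 2-silyloxyfuran 33 (not isolated), via silylated aldol adduct 34 (not isolated)
Conditions: t-BuMe2SiOTf, i-Pr2NEt, CH2Cl2, 0 °C → rt; then DBU, rt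
Reagents that add atoms: none
Why: Vinylogous Mukaiyama aldol addition of the in-situ 2-silyloxyfuran through its C5 to the aldehyde (1,2-addition, since the enal β-carbon C13 is fully substituted) followed by base-induced E1cB loss of silanolate should give the γ-alkylidene butenolide, the Z isomer being favoured because it avoids the clash between the ring methyl group and the chain.

Step 18
Reactants: 35 (5Z)-5-[(2E)-3-{[tert-butyl(dimethyl)silyloxy]methyl}-5-[(4aS,8aS)-2,5,5,8a-tetramethyl-3,4,4a,5,6,7,8,8a-octahydronaphthalen-1-yl]pent-2-en-1-ylidene]-4-methylfuran-2(5H)-one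
Product: 36 (5Z)-5-[(2E)-3-(hydroxymethyl)-5-[(4aS,8aS)-2,5,5,8a-tetramethyl-3,4,4a,5,6,7,8,8a-octahydronaphthalen-1-yl]pent-2-en-1-ylidene]-4-methylfuran-2(5H)-one
Conditions: HF·pyridine, THF/pyridine, 0 °C → rt
Reagents that add atoms: none
Why: Buffered HF·pyridine cleaves the primary allylic silyl ether under non-basic conditions that should spare the base-sensitive alkylidene butenolide and both side-chain double-bond geometries.

Compound list

1 | but-3-yn-1-ol | C#CCCO | starting material
2 | 1-bromo-3-chloropropane | ClCCCBr | starting material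
3 | dilithium salt of but-3-yn-1-ol (alkoxide–acetylide) | [Li]C#CCCO[Li] | intermediate
4 | 7-chlorohept-3-yn-1-ol | OCCC#CCCCCl | intermediate
5 | cyclic alkenylmagnesium alkoxide (five-membered oxamagnesacycle, methyl cis to magnesium) | C/C(CCCCl)=C1/CCO[Mg]1 | intermediate
6 | (3E)-7-chloro-3-iodo-4-methylhept-3-en-1-ol | OCC/C(I)=C(C)\CCCCl | intermediate
7 | 4,4,5,5-tetramethyl-2-(prop-1-en-2-yl)-1,3,2-dioxaborolane | CC(=C)B1OC(C)(C)C(C)(C)O1 | starting material
8 | (3E)-7-chloro-4-methyl-3-(prop-1-en-2-yl)hept-3-en-1-ol | OCC/C(C(C)=C)=C(C)\CCCCl | intermediate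
9 | [(3E)-7-chloro-4-methyl-3-(prop-1-en-2-yl)hept-3-en-1-yl]oxy-triisopropylsilane | CC(C)[Si](C(C)C)(C(C)C)OCC/C(C(C)=C)=C(C)\CCCCl | intermediate
10 | 2-methylpropanenitrile | CC(C)C#N | starting material
11 | lithiated 2-methylpropanenitrile (lithium keteniminate) | CC(C)=C=N[Li] | intermediate
12 | (6E)-2,2,6,8-tetramethyl-7-[2-(triisopropylsilyloxy)ethyl]nona-6,8-dienenitrile | N#CC(C)(C)CCC/C(C)=C(/C(C)=C)CCO[Si](C(C)C)(C(C)C)C(C)C | intermediate
13 | N-diisobutylaluminio aldimine of 14 | CC(C)C[Al](CC(C)C)N=CC(C)(C)CCC/C(C)=C(/C(C)=C)CCO[Si](C(C)C)(C(C)C)C(C)C | intermediate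
14 | (6E)-2,2,6,8-tetramethyl-7-[2-(triisopropylsilyloxy)ethyl]nona-6,8-dienal | O=CC(C)(C)CCC/C(C)=C(/C(C)=C)CCO[Si](C(C)C)(C(C)C)C(C)C | intermediate
15 | (2E,8E)-N-methoxy-N,4,4,8,10-pentamethyl-9-[2-(triisopropylsilyloxy)ethyl]undeca-2,8,10-trienamide | CON(C)C(=O)/C=C/C(C)(C)CCC/C(C)=C(/C(C)=C)CCO[Si](C(C)C)(C(C)C)C(C)C | intermediate
16 | aluminium-chelated hemiaminal from 15 (O-diisobutylaluminio N-methoxy-N-methyl hemiaminal) | CON(C)C(O[Al](CC(C)C)CC(C)C)/C=C/C(C)(C)CCC/C(C)=C(/C(C)=C)CCO[Si](C(C)C)(C(C)C)C(C)C | intermediate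
17 | (2E,8E)-4,4,8,10-tetramethyl-9-[2-(triisopropylsilyloxy)ethyl]undeca-2,8,10-trienal | O=C/C=C/C(C)(C)CCC/C(C)=C(/C(C)=C)CCO[Si](C(C)C)(C(C)C)C(C)C | intermediate
18 | E-iminium trifluoroacetate of 17 with the (2S,5S)-imidazolidinone | CN1C(=O)[C@H](Cc2ccccc2)/[N+](=C\C=C\C(C)(C)CCC/C(C)=C(/C(C)=C)CCO[Si](C(C)C)(C(C)C)C(C)C)[C@@H]1C(C)(C)C.[O-]C(=O)C(F)(F)F | intermediate
19 | iminium trifluoroacetate of cycloadduct 20 with the (2S,5S)-imidazolidinone | CC(C)[Si](C(C)C)(C(C)C)OCCC1=C(C)C[C@H](/C=[N+]3/[C@H](C(C)(C)C)N(C)C(=O)[C@@H]3Cc4ccccc4)[C@H]2C(C)(C)CCC[C@]12C.[O-]C(=O)C(F)(F)F | intermediate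
20 | (1S,4aS,8aS)-3,4a,8,8-tetramethyl-4-[2-(triisopropylsilyloxy)ethyl]-1,2,4a,5,6,7,8,8a-octahydronaphthalene-1-carbaldehyde (trans-fused; 5S,6S,10S in terpenoid numbering) | CC(C)[Si](C(C)C)(C(C)C)OCCC1=C(C)C[C@H](C=O)[C@H]2C(C)(C)CCC[C@]12C | intermediate
21 | triisopropyl{2-[(4aS,8aS)-2,5,5,8a-tetramethyl-3,4,4a,5,6,7,8,8a-octahydronaphthalen-1-yl]ethoxy}silane | CC(C)[Si](C(C)C)(C(C)C)OCCC1=C(C)CC[C@H]2C(C)(C)CCC[C@]12C | intermediate
22 | 2-[(4aS,8aS)-2,5,5,8a-tetramethyl-3,4,4a,5,6,7,8,8a-octahydronaphthalen-1-yl]ethan-1-ol | OCCC1=C(C)CC[C@H]2C(C)(C)CCC[C@]12C | intermediate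
23 | (4aS,8aS)-1-(2-iodoethyl)-2,5,5,8a-tetramethyl-3,4,4a,5,6,7,8,8a-octahydronaphthalene | ICCC1=C(C)CC[C@H]2C(C)(C)CCC[C@]12C | intermediate
24 | but-2-yne-1,4-diol | OCC#CCO | starting material
25 | 4-{[tert-butyl(dimethyl)silyl]oxy}but-2-yn-1-ol | OCC#CCO[Si](C)(C)C(C)(C)C | intermediate
26 | sodium cyclic alkenylalanate (five-membered oxaaluminacycle, aluminium on C3) | [Na+].COCCO[Al-]1(OCCOC)OCC=C1CO[Si](C)(C)C(C)(C)C | intermediate
27 | (2Z)-4-{[tert-butyl(dimethyl)silyl]oxy}-3-iodobut-2-en-1-ol | OC/C=C(I)/CO[Si](C)(C)C(C)(C)C | intermediate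
28 | alkyllithium from 23 (lithium in place of iodine) | [Li]CCC1=C(C)CC[C@H]2C(C)(C)CCC[C@]12C | intermediate
29 | lithium B-alkyl-B-methoxy-9-borabicyclo[3.3.1]nonane borate from 28 | [Li+].CO[B-]1(CCC3=C(C)CC[C@H]4C(C)(C)CCC[C@]34C)C2CCCC1CCC2 | intermediate
30 | (2E)-3-{[tert-butyl(dimethyl)silyloxy]methyl}-5-[(4aS,8aS)-2,5,5,8a-tetramethyl-3,4,4a,5,6,7,8,8a-octahydronaphthalen-1-yl]pent-2-en-1-ol | OC/C=C(/CO[Si](C)(C)C(C)(C)C)CCC1=C(C)CC[C@H]2C(C)(C)CCC[C@]12C | intermediate
31 | (2E)-3-{[tert-butyl(dimethyl)silyloxy]methyl}-5-[(4aS,8aS)-2,5,5,8a-tetramethyl-3,4,4a,5,6,7,8,8a-octahydronaphthalen-1-yl]pent-2-enal | O=C/C=C(/CO[Si](C)(C)C(C)(C)C)CCC1=C(C)CC[C@H]2C(C)(C)CCC[C@]12C | intermediate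
32 | 4-methylfuran-2(5H)-one | CC1=CC(=O)OC1 | starting material
33 | tert-butyl(dimethyl)[(4-methylfuran-2-yl)oxy]silane | CC1=COC(O[Si](C)(C)C(C)(C)C)=C1 | intermediate
34 | silylated vinylogous aldol adduct (C5-substituted 4-methylfuran-2(5H)-one; mixture at the two new sp3 centres) | CC1=CC(=O)OC1C(O[Si](C)(C)C(C)(C)C)/C=C(/CO[Si](C)(C)C(C)(C)C)CCC2=C(C)CC[C@H]3C(C)(C)CCC[C@]23C | intermediate
35 | (5Z)-5-[(2E)-3-{[tert-butyl(dimethyl)silyloxy]methyl}-5-[(4aS,8aS)-2,5,5,8a-tetramethyl-3,4,4a,5,6,7,8,8a-octahydronaphthalen-1-yl]pent-2-en-1-ylidene]-4-methylfuran-2(5H)-one | CC1=CC(=O)O/C1=C\C=C(\CO[Si](C)(C)C(C)(C)C)CCC2=C(C)CC[C@H]3C(C)(C)CCC[C@]23C | intermediate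
36 | (5Z)-5-[(2E)-3-(hydroxymethyl)-5-[(4aS,8aS)-2,5,5,8a-tetramethyl-3,4,4a,5,6,7,8,8a-octahydronaphthalen-1-yl]pent-2-en-1-ylidene]-4-methylfuran-2(5H)-one | CC1=CC(=O)O/C1=C\C=C(\CO)CCC1=C(C)CC[C@H]2C(C)(C)CCC[C@]12C | target

Total step count: 18 steps. Longest linear sequence: 16 steps (steps 1–12 and 15–18); the C13–C15 building block 27 is made in 2 steps (13–14).

Steps most likely to fail

Step 9 (cycloaddition). The twisted, fully substituted diene may not reach its cisoid geometry before acid-induced double-bond migration sets in, or the cycloaddition may proceed with poor endo/exo or facial control. The fallback replaces aminocatalysis by a covalent chiral auxiliary with chelating Lewis-acid activation, a known reaction type for trienimides. It sets out from trienal 17, which is oxidised (NaClO2, NaH2PO4, 2-methylbut-2-ene, t-BuOH/H2O) to the (2E,8E)-trienoic acid F1. Pivaloyl chloride/Et3N converts this into the mixed pivalic anhydride F2 (not isolated), which acylates lithiated (4S)-4-benzyl-1,3-oxazolidin-2-one to give the trienimide F3. Me2AlCl (1.4 equiv, CH2Cl2, −30 °C → rt) should then promote the auxiliary-controlled endo cycloaddition to the cycloadduct imide F4, the same chelate model predicting the 5S,10S series. LiBH4 (Et2O, H2O, 0 °C) releases the C6 hydroxymethyl compound F5, and Dess–Martin oxidation brings the sequence back to the route at aldehyde 20.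

Step 17 (butenolide annulation). The silyloxyfuran may add in a conjugate instead of a 1,2 sense, or the elimination may be incomplete or unselective, giving E/Z mixtures at the exocyclic double bond or erosion of the C13=C14 geometry through the allylic silyl ether. The fallback closes the lactone onto an alkyne instead. It sets out from enal 31, which undergoes Corey–Fuchs homologation: CBr4/PPh3 (CH2Cl2, 0 °C) gives the 1,1-dibromodiene F8, and n-BuLi (THF, −78 °C) then gives the terminal enyne F9. Sonogashira coupling of F9 with (2Z)-3-iodobut-2-enoic acid F10 (from but-2-ynoic acid, NaI, AcOH, 115 °C) under Pd(PPh3)4, CuI, Et3N, MeCN is followed in the same flask by 5-exo-dig lactonisation of the enynoic acid, which is inherently Z-selective and returns to the route at 35.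

Step 10 (decarbonylation). CO extrusion at the hindered secondary formyl group may stall, the alkylrhodium intermediate may undergo β-hydride elimination, or a rhodium hydride may shift the C8=C9 double bond. The fallback uses radical decarboxylation in place of the transition-metal step. It sets out from aldehyde 20, which is oxidised (NaClO2, NaH2PO4, 2-methylbut-2-ene, t-BuOH/H2O) to the C6 carboxylic acid F6. Coupling with 1-hydroxypyridine-2(1H)-thione (DCC, DMAP, CH2Cl2, dark) gives the thiohydroxamate ester F7, and visible-light irradiation with t-BuSH (Barton reductive decarboxylation) returns to the route at 21.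

Further compounds

F1 | step 9 | (2E,8E)-4,4,8,10-tetramethyl-9-[2-(triisopropylsilyloxy)ethyl]undeca-2,8,10-trienoic acid | OC(=O)/C=C/C(C)(C)CCC/C(C)=C(/C(C)=C)CCO[Si](C(C)C)(C(C)C)C(C)C
F2 | step 9 | mixed anhydride of F1 with pivalic acid | CC(C)(C)C(=O)OC(=O)/C=C/C(C)(C)CCC/C(C)=C(/C(C)=C)CCO[Si](C(C)C)(C(C)C)C(C)C
F3 | step 9 | (4S)-4-benzyl-3-[(2E,8E)-4,4,8,10-tetramethyl-9-[2-(triisopropylsilyloxy)ethyl]undeca-2,8,10-trienoyl]-1,3-oxazolidin-2-one | O=C(/C=C/C(C)(C)CCC/C(C)=C(/C(C)=C)CCO[Si](C(C)C)(C(C)C)C(C)C)N1[C@@H](Cc2ccccc2)COC1=O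
F4 | step 9 | cycloadduct imide: (4S)-4-benzyl-3-{[(1S,4aS,8aS)-3,4a,8,8-tetramethyl-4-[2-(triisopropylsilyloxy)ethyl]-1,2,4a,5,6,7,8,8a-octahydronaphthalen-1-yl]carbonyl}-1,3-oxazolidin-2-one | CC(C)[Si](C(C)C)(C(C)C)OCCC1=C(C)C[C@H](C(=O)N3[C@@H](Cc4ccccc4)COC3=O)[C@H]2C(C)(C)CCC[C@]12C
F5 | step 9 | {(1S,4aS,8aS)-3,4a,8,8-tetramethyl-4-[2-(triisopropylsilyloxy)ethyl]-1,2,4a,5,6,7,8,8a-octahydronaphthalen-1-yl}methanol | CC(C)[Si](C(C)C)(C(C)C)OCCC1=C(C)C[C@H](CO)[C@H]2C(C)(C)CCC[C@]12C
F6 | step 10 | (1S,4aS,8aS)-3,4a,8,8-tetramethyl-4-[2-(triisopropylsilyloxy)ethyl]-1,2,4a,5,6,7,8,8a-octahydronaphthalene-1-carboxylic acid | CC(C)[Si](C(C)C)(C(C)C)OCCC1=C(C)C[C@H](C(O)=O)[C@H]2C(C)(C)CCC[C@]12C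
F7 | step 10 | 2-thioxopyridin-1(2H)-yl ester of F6 (thiohydroxamate ester) | CC(C)[Si](C(C)C)(C(C)C)OCCC1=C(C)C[C@H](C(=O)On3ccccc3=S)[C@H]2C(C)(C)CCC[C@]12C
F8 | step 17 | 1,1-dibromodiene from 31 (CBr2 in place of the aldehyde oxygen; 3E) | BrC(Br)=C/C=C(/CO[Si](C)(C)C(C)(C)C)CCC1=C(C)CC[C@H]2C(C)(C)CCC[C@]12C
F9 | step 17 | terminal enyne from F8 (3E) | C#C/C=C(/CO[Si](C)(C)C(C)(C)C)CCC1=C(C)CC[C@H]2C(C)(C)CCC[C@]12C
F10 | step 17 | (2Z)-3-iodobut-2-enoic acid | C/C(I)=C/C(O)=O
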